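**Plan**

- Retrosynthesis: the C-x–CH=CMe2 alkene is cut first (Wittig; the side chain is carried as an ester). Then the C-x–C-y and O4–C-z bonds of pyran ring A are cut together in one [4+2] event that also separates the two quinolone halves (C-x = side-chain CH, C-y = ring-fusion CH next to CMe2, C-z = ring-fusion O–CH).
- Enabling feature: ring A, the dihydropyran on the cis C-y–C-z junction, is the formal cycloadduct of the O4=C4–C3=CH oxadiene of a 3-alkylidene-1-methylquinoline-2,4-dione with the C3=C4 alkene of the 2H-pyran (ring B) of N-methylflindersine. The target is thus a hetero-Diels–Alder dimer of that alkaloid.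
- Forward order: both quinolone bicycles are bought as 4-hydroxy-1-methylquinolin-2-one. Ring B closes first (prenal, Knoevenagel/6π-oxa-electrocyclisation). Ring A closes last, in the step that joins the halves, using a glyoxylate-derived oxadiene that cannot electrocyclise. Ester to alcohol to aldehyde to isobutenyl follows.
- Stereochemistry: C-x, C-y and C-z all arise in the cycloaddition. A chiral copper bis(oxazoline) complex chooses the oxadiene face, the exo approach relates C-y to C-x, and suprafacial addition to the cis ring alkene gives the cis fusion. Later steps break no bond at these centres.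

Key step: step 2

Labels: quinolone A and ring A are the half derived from the oxadiene; quinolone B and ring B (with CMe2) are the N-methylflindersine half. In the ester, alcohol, aldehyde and target the configuration is C-x S, C-y S, C-z R. The hydrogens at C-y and C-z are cis, and the C-x substituent is trans to the C-y–CMe2 bond.

The enantiomer of the ligand in step 2 is chosen so that it leads to this configuration. The sense of induction cannot be predicted with confidence for this new substrate class; the first run shows the sense, and both enantiomers of the ligand are equally available.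

**Route**

Step 1
Reactants: 1 4-hydroxy-1-methylquinolin-2(1H)-one; 2 3-methylbut-2-enal (prenal)
Product: 4 N-methylflindersine (2,2,6-trimethyl-2H-pyrano[3,2-c]quinolin-5(6H)-one), via 1-oxatriene 3 (not isolated)
Conditions: ethylenediammonium diacetate (10 mol%), DMF, 100 °C
Reagents that add atoms: none
Why: Knoevenagel condensation at C3 of 1 gives the 1-oxatriene 3 (side chain cis to the C4 carbonyl), which closes through the C4 oxygen by 6π-oxa-electrocyclisation to the 2-quinolone-fused 2H-pyran (ring B), the established one-flask route to N-methylflindersine from these two components, and no stereocentre is formed.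

Step 2
Reactants: 1 4-hydroxy-1-methylquinolin-2(1H)-one; 5 ethyl glyoxylate; 4 N-methylflindersine
Product: 7 ethyl ester of the (x S, y S, z R) bis-pyranoquinolone (CO2Et at C-x, rings A and B cis-fused), via alkylidene dione oxadiene 6 (not isolated)
Conditions: Cu(OTf)2 (10 mol%), 2,2'-isopropylidenebis(4-tert-butyl-2-oxazoline) (11 mol%, using the enantiomer that gives the (x S, y S, z R) product), 4 Å MS, CH2Cl2, 0 °C to rt; 5 (2 equiv, freshly distilled), 4 (1.5 equiv), solid 1 added in portions
Reagents that add atoms: none
Why: Proposed new method: 1 and Lewis-acid-activated 5 condense (aldol, then loss of water onto the sieves) to oxadiene 6, whose isomer with the ester cis to the lactam C2 carbonyl binds divalent copper between that lactam oxygen and the ester carbonyl (a maleate-like seven-membered chelate, since the two ring carbonyls point apart and cannot hold one metal), which lowers the LUMO of the O4=C4–C3=CH diene, keeps the ester on its outer side and leaves O4 free; the pyran alkene of 4, the far end of a 1-alkoxydiene, then attacks the ester-bearing carbon through its carbon next to CMe2, and O4 closes on the benzylic cation that quinolone B stabilises, an asynchronous inverse-electron-demand [4+2] cycloaddition. The closest known reaction types are the three-component domino Knoevenagel/hetero-Diels–Alder reaction of 4-hydroxyquinolones and 4-hydroxycoumarins with aldehydes and electron-rich alkenes, and inverse-demand hetero-Diels–Alder and Michael reactions of two-point-binding unsaturated carbonyl compounds under copper bis(oxazoline) catalysis, whereas the pairing with a 2H-pyran alkene and the enantioselective form are new. Ring A, a six-membered dihydropyran, closes in this [4+2] mode (C-x–C-y bond first, O4–C-z bond second) onto ring B, which is already present in 4. C-x is set by the ligand, whose tert-butyl groups screen one face of the bound oxadiene; C-y is set relative to C-x by the exo approach of ring B, which keeps the CMe2 carbon away from the lactam carbonyl and the metal and places the ester trans to the C-y–CMe2 bond; C-z follows from suprafacial addition to the cis ring alkene, hence the cis fusion. The step needs face, exo/endo, regio- and periselectivity: the polarity of both partners fixes the regiochemistry, copper on O2 and the greater stability of the 2-quinolone direct closure through O4, and excess 5 and 4 with slow dosing of the sparingly soluble 1 keep the oxadiene from being captured by a second molecule of 1. Any endo adduct is removed at this stage by chromatography and crystallisation, because base equilibration at C-x would turn it into the enantiomer of 7 and not into 7.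

Step 3
Reactants: 7 ethyl ester of the (x S, y S, z R) bis-pyranoquinolone
Product: 8 primary alcohol (CH2OH at C-x) of the (x S, y S, z R) bis-pyranoquinolone
Conditions: LiBH4, THF, 0 °C to rt
Reagents that add atoms: none
Why: Borohydride reduction of the ester gives the primary alcohol chemoselectively, the two 2-quinolone lactams (vinylogous aromatic amides) and the benzylic C-z–O bond being inert to LiBH4, and no bond to a stereocentre is broken while C-x, alpha to the ester, already holds its more stable trans arrangement.

Step 4
Reactants: 8 primary alcohol of the (x S, y S, z R) bis-pyranoquinolone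
Product: 9 aldehyde (CHO at C-x) of the (x S, y S, z R) bis-pyranoquinolone
Conditions: Dess–Martin periodinane, CH2Cl2, 0 °C to rt
Reagents that add atoms: none
Why: Dess–Martin oxidation stops cleanly at the aldehyde under near-neutral, non-aqueous conditions and spares the electron-rich quinolones; C-x becomes enolisable but already has the more stable arrangement (formyl group trans to the C-y–CMe2 bond), so no base treatment is applied and the aldehyde is taken directly into step 5.

Step 5
Reactants: 9 aldehyde of the (x S, y S, z R) bis-pyranoquinolone; 10 isopropyltriphenylphosphonium iodide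
Product: 12 target CNP0210533.1 (2-methylprop-1-enyl at C-x; C-x S, C-y S, C-z R), via isopropylidenetriphenylphosphorane 11 (not isolated)
Conditions: 10, KN(SiMe3)2, THF, 0 °C; then 9, −78 °C to rt
Reagents that add atoms: none
Why: Wittig olefination with the lithium-free non-stabilised ylide 11 should add to the aldehyde at low temperature faster than it enolises it, the symmetrical isopropylidene terminus leaves no alkene geometry to control, and no stereocentre is touched, so the configuration set in step 2 is carried into 12.

**Compound list**

1 | 4-hydroxy-1-methylquinolin-2(1H)-one | Cn1c(=O)cc(O)c2ccccc12 | starting material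
2 | 3-methylbut-2-enal (prenal) | CC(C)=CC=O | starting material
3 | (E)-1-methyl-3-(3-methylbut-2-en-1-ylidene)quinoline-2,4(1H,3H)-dione (side chain cis to the C4 carbonyl; transient 1-oxatriene) | CC(C)=C/C=C1\C(=O)c2ccccc2N(C)C1=O | intermediate
4 | N-methylflindersine (2,2,6-trimethyl-2H-pyrano[3,2-c]quinolin-5(6H)-one) | CC1(C)C=Cc2c(O1)c1ccccc1n(C)c2=O | intermediate
5 | ethyl glyoxylate | CCOC(=O)C=O | starting material
6 | ethyl (Z)-2-(1-methyl-2,4-dioxo-1,4-dihydroquinolin-3(2H)-ylidene)acetate (ester cis to the C2 lactam carbonyl; transient oxadiene) | CCOC(=O)/C=C1/C(=O)c2ccccc2N(C)C1=O | intermediate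
7 | ethyl ester of the (x S, y S, z R) bis-pyranoquinolone (CO2Et at C-x) | CCOC(=O)[C@@H]1c2c(c3ccccc3n(C)c2=O)O[C@H]2c3c(c4ccccc4n(C)c3=O)OC(C)(C)[C@@H]12 | intermediate
8 | primary alcohol of the (x S, y S, z R) bis-pyranoquinolone (CH2OH at C-x) | OC[C@@H]1c2c(c3ccccc3n(C)c2=O)O[C@H]2c3c(c4ccccc4n(C)c3=O)OC(C)(C)[C@@H]12 | intermediate
9 | aldehyde of the (x S, y S, z R) bis-pyranoquinolone (CHO at C-x) | O=C[C@@H]1c2c(c3ccccc3n(C)c2=O)O[C@H]2c3c(c4ccccc4n(C)c3=O)OC(C)(C)[C@@H]12 | intermediate
10 | isopropyltriphenylphosphonium iodide | CC(C)[P+](c1ccccc1)(c1ccccc1)c1ccccc1.[I-] | starting material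
11 | isopropylidenetriphenylphosphorane (ylide, formed in the flask) | CC(C)=P(c1ccccc1)(c1ccccc1)c1ccccc1 | intermediate
12 | CNP0210533.1, (x S, y S, z R) bis-pyranoquinolone with 2-methylprop-1-enyl at C-x | CC(C)=C[C@@H]1c2c(c3ccccc3n(C)c2=O)O[C@H]2c3c(c4ccccc4n(C)c3=O)OC(C)(C)[C@@H]12 | target

**Step count**

Total steps: 5. Longest linear sequence: 5 steps (1 to 4 to 7 to 8 to 9 to 12).

**Steps most likely to fail**

Step 2. Three things may go wrong:
- The hindered pyran alkene may add too slowly under the mild catalytic conditions, so that the oxadiene is consumed by a second molecule of 1.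
- The seven-membered copper chelate may organise the oxadiene too loosely for good face selectivity.
- The exo/endo preference may be weak.

The fallback uses the known thermal three-component reaction and separates the enantiomeric series through a covalently bound auxiliary. It sets out from 1 and 4. (1R,2S,5R)-Menthyl glyoxylate (commercial as its hydrate) is condensed with 1 (ethylenediammonium diacetate, 4 Å MS, toluene, 80–100 °C) in the presence of excess 4. The transient menthyl oxadiene F1 is trapped by 4 in an uncatalysed domino Knoevenagel/hetero-Diels–Alder reaction. The diastereomeric adducts are separated by chromatography and crystallisation. The menthyl ester F2 with the (x S, y S, z R) core is then reduced with LiBH4 in THF, which brings the route back at 8.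

Step 5. The basic, hindered ylide may enolise the alpha-branched aldehyde instead of adding to it, which would give low conversion and possible erosion at C-x. The fallback sets out from 9 and avoids a basic carbon nucleophile. Takai methylenation (Zn, CH2I2, Ti(OiPr)4, THF, rt) should give the vinyl compound F3. Cross-metathesis of F3 with 2-methylbut-2-ene (second-generation Grubbs catalyst, CH2Cl2, 40 °C) installs the isopropylidene terminus and comes back to the route at 12.

Step 4. The alpha-(quinolonyl) aldehyde may enolise toward the quinolone-conjugated enol during oxidation and isolation, with loss of C-x integrity or oxidative degradation. The fallback sets out from 8 and never passes through an aldehyde; the Wittig partners are exchanged. Appel iodination (I2, PPh3, imidazole, CH2Cl2) should give the primary iodide F4. Heating with PPh3 in MeCN should give the phosphonium iodide F5. Its ylide (KN(SiMe3)2, THF, −78 °C) is condensed with acetone, which comes back to the route at 12.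

**Further compounds**

F1 | step 2 | (1R,2S,5R)-menthyl (Z)-2-(1-methyl-2,4-dioxo-1,4-dihydroquinolin-3(2H)-ylidene)acetate (transient oxadiene) | CC(C)[C@@H]5CC[C@@H](C)C[C@H]5OC(=O)/C=C1/C(=O)c2ccccc2N(C)C1=O
F2 | step 2 | (1R,2S,5R)-menthyl ester of the (x S, y S, z R) bis-pyranoquinolone (menthyl analogue of 7) | CC(C)[C@@H]5CC[C@@H](C)C[C@H]5OC(=O)[C@@H]1c2c(c3ccccc3n(C)c2=O)O[C@H]2c3c(c4ccccc4n(C)c3=O)OC(C)(C)[C@@H]12
F3 | step 5 | vinyl compound (CH=CH2 at C-x) of the (x S, y S, z R) bis-pyranoquinolone | C=C[C@@H]1c2c(c3ccccc3n(C)c2=O)O[C@H]2c3c(c4ccccc4n(C)c3=O)OC(C)(C)[C@@H]12
F4 | step 4 | primary iodide (CH2I at C-x) of the (x S, y S, z R) bis-pyranoquinolone | IC[C@@H]1c2c(c3ccccc3n(C)c2=O)O[C@H]2c3c(c4ccccc4n(C)c3=O)OC(C)(C)[C@@H]12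
F5 | step 4 | triphenylphosphonium iodide (CH2PPh3 at C-x) of the (x S, y S, z R) bis-pyranoquinolone | [I-].c1ccc(cc1)[P+](c1ccccc1)(c1ccccc1)C[C@@H]1c2c(c3ccccc3n(C)c2=O)O[C@H]2c3c(c4ccccc4n(C)c3=O)OC(C)(C)[C@@H]12
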